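**Retrosynthetic overview**

- The route rests on the 2,6,6-trimethylcyclohex-2-en-1-yl ring. Its only CH stereocentre lies between the C(CH3)2 carbon and the C(CH3)=CH alkene, and the ring is the head unit of a regular head-to-tail isoprenoid chain. The C(CH3)2–CH ring bond is therefore the bond formed when a protonated terminal (CH3)2C=CH alkene is attacked by the next trisubstituted alkene.
- That bond, the ring, the stereocentre and the endocyclic alkene are made first, in one cyclase-mediated monocyclisation of (E)-geranylacetone to (S)-dihydro-alpha-ionone. This is the only ring, so no further ring formation follows.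
- The methyl ketone is converted to a terminal alkyne. Zirconium-catalysed methylalumination with oxirane trapping builds the (E)-trisubstituted alkene and the CH2CH2 spacer, and the resulting homoallylic alcohol is turned into the iodide.
- The bond between the chain CH2 and the substituted carbon of the but-2-ene-1,4-diol unit is cut as an sp3–sp2 Negishi coupling. The partner is the bis-silyl ether of (Z)-2-iodobut-2-ene-1,4-diol, whose geometry is fixed by trans-hydroalumination and iodination of but-2-yne-1,4-diol.
- Desilylation and acetylation finish the target.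

Key step: step 1

Remark: the ring stereocentre keeps the CIP order C(CH3)=CH > C(CH3)2 > CH2 > H in every compound from 2 to 19, so it is (S) throughout. Isomerically pure commercial (E)-geranylacetone is assumed, and the cyclase variant is assumed to come from a screened panel of active-site variants.

**Route**

Step 1
Reactants: 1 (E)-geranylacetone [(5E)-6,10-dimethylundeca-5,9-dien-2-one]
Product: 2 (S)-dihydro-alpha-ionone [4-[(1S)-2,6,6-trimethylcyclohex-2-en-1-yl]butan-2-one]
Conditions: engineered squalene–hopene cyclase variant (Alicyclobacillus acidocaldarius enzyme, E. coli whole cells or lysate), citrate buffer pH 6.0, sodium dodecyl sulfate (0.2% w/v), 30 °C, 24–48 h; EtOAc extraction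
Reagents that add atoms: none
Why: Proposed new method: the catalytic aspartic acid of the cyclase (DXDD motif) protonates the terminal C9=C10 alkene of 1 at C9 in the Markovnikov sense, the C5=C6 alkene attacks the C10 cation through C5 in a 6-endo-trig cation–olefin closure that forms the C5–C10 bond and the six-membered ring, and the tertiary C6 cation should be quenched by loss of a C7 proton to give the endocyclic C6=C7 alkene. The closest known reaction type is the class 2 cyclase monocyclisation of this same substrate that ends with methyl deprotonation (exocyclic gamma isomer), together with the cyclase conversion of homofarnesol into ambroxide; what is new is steering the final proton loss to the ring CH2. The single new stereocentre (C5) is set by the enzyme pocket and not by the substrate: the chair-like prefold presents the alkene face that leads to the 5-alpha hydrogen of hopene-type products, which corresponds to (S) here. The step needs face selection at C5, C7–H loss in preference to methyl C–H or C5–H loss, and no capture of the cation by the carbonyl oxygen. The first is inherited from the native fold and the (E) geometry of C5=C6, the second is to be secured by selecting active-site variants that place the basic residue or water next to C7, and the third by hydrogen-bond anchoring of the ketone, which holds the chain extended. Because 1 has only two alkenes, a second carbocyclisation cannot follow.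

Step 2
Reactants: 2 (S)-dihydro-alpha-ionone
Product: 4 diethyl 4-[(1S)-2,6,6-trimethylcyclohex-2-en-1-yl]but-1-en-2-yl phosphate, via lithium enolate 3 (not isolated)
Conditions: LiN(iPr)2 (1.1 equiv), THF, −78 °C; ClP(O)(OEt)2 (1.2 equiv), −78 °C → rt
Reagents that add atoms: diethyl chlorophosphate, CCOP(=O)(Cl)OCC
Why: kinetic deprotonation of the methyl ketone by LiN(iPr)2 should occur on the methyl side and the enolate is O-phosphorylated (enol phosphate formation); the ring stereocentre is three bonds from the carbonyl and is not enolisable.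

Step 3
Reactants: 4 enol phosphate
Product: 6 (6S)-6-(but-3-yn-1-yl)-1,5,5-trimethylcyclohex-1-ene, via lithium acetylide 5 (not isolated)
Conditions: LiN(iPr)2 (2.3 equiv), THF, −78 °C → rt; H2O quench
Reagents that add atoms: none
Why: base-induced beta-elimination of diethyl phosphate from the 1,1-disubstituted enol phosphate (Negishi methyl ketone to alkyne protocol) should give the terminal alkyne, held as its lithium acetylide under the excess base until the quench.

Step 4
Reactants: 6 terminal alkyne; 7 oxirane
Product: 10 (3E)-4-methyl-6-[(1S)-2,6,6-trimethylcyclohex-2-en-1-yl]hex-3-en-1-ol, via alkenyldimethylalane 8 (not isolated), via lithium alkenylaluminate 9 (not isolated)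
Conditions: Me3Al (2.5 equiv), Cp2ZrCl2 (0.25 equiv), CH2Cl2, 0 °C → rt; volatiles removed; n-BuLi (1.0 equiv), hexane/THF, −78 → 0 °C; oxirane (excess), 0 °C → rt; aq potassium sodium tartrate
Reagents that add atoms: trimethylaluminium, C[Al](C)C
Why: Negishi zirconium-catalysed methylalumination adds CH3 and Al syn across the terminal alkyne with Al on the terminal carbon, and the derived aluminate transfers the alkenyl group to oxirane with retention, which fixes the (E) trisubstituted alkene; the trisubstituted ring alkene is inert to carboalumination.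

Step 5
Reactants: 10 homoallylic alcohol
Product: 11 (6S)-6-[(3E)-6-iodo-3-methylhex-3-en-1-yl]-1,5,5-trimethylcyclohex-1-ene
Conditions: PPh3, I2, imidazole, CH2Cl2, 0 °C → rt
Reagents that add atoms: iodine, II
Why: Appel-type iodination converts the primary alcohol into the iodide by SN2 displacement of the alkoxyphosphonium ion under non-acidic conditions that leave both trisubstituted alkenes alone.

Step 6
Reactants: 12 but-2-yne-1,4-diol
Product: 14 (2Z)-2-iodobut-2-ene-1,4-diol, via cyclic sodium alkenylalanate 13 (not isolated)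
Conditions: NaAlH2(OCH2CH2OMe)2 (Red-Al, toluene solution, 3 equiv), THF, 0 °C → rt; EtOAc; I2, THF, −78 → 0 °C; aq Na2S2O3, aq potassium sodium tartrate
Reagents that add atoms: iodine, II
Why: alkoxide-directed trans-hydroalumination places H and Al anti across the symmetric alkyne, and iodinolysis of the C–Al bond with retention should give the alkenyl iodide in which the two CH2OH groups are trans.

Step 7
Reactants: 14 iodo diol
Product: 15 (2Z)-1,4-bis[(tert-butyldimethylsilyl)oxy]-2-iodobut-2-ene
Conditions: TBSCl (2.4 equiv), imidazole, DMF, rt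
Reagents that add atoms: tert-butyldimethylsilyl chloride, CC(C)(C)[Si](C)(C)Cl
Why: standard silylation of both primary allylic alcohols removes the acidic OH groups before the organozinc coupling.

Step 8
Reactants: 11 homoallylic iodide; 15 alkenyl iodide
Product: 17 (2E)-1,4-bis[(tert-butyldimethylsilyl)oxy]-2-[(3E)-4-methyl-6-[(1S)-2,6,6-trimethylcyclohex-2-en-1-yl]hex-3-en-1-yl]but-2-ene, via alkylzinc iodide 16 (not isolated)
Conditions: Zn dust (activated with BrCH2CH2Br and Me3SiCl), LiCl, THF, 40 °C; then 15, PdCl2(dppf) (5 mol %), THF, rt → 50 °C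
Reagents that add atoms: none
Why: zinc insertion into the primary C–I bond gives an alkylzinc iodide that undergoes Negishi sp3–sp2 cross-coupling with the alkenyl iodide with retention of alkene geometry, so the chain ends up cis to the CH2O group on the neighbouring alkene carbon and the two CH2O groups stay trans; the bidentate dppf ligand disfavours beta-hydride elimination.

Step 9
Reactants: 17 bis-silyl ether
Product: 18 (2E)-2-[(3E)-4-methyl-6-[(1S)-2,6,6-trimethylcyclohex-2-en-1-yl]hex-3-en-1-yl]but-2-ene-1,4-diol
Conditions: Bu4NF (2.5 equiv), THF, 0 °C → rt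
Reagents that add atoms: none
Why: fluoride-mediated desilylation cleaves both primary TBS ethers under near-neutral conditions that do not affect the three alkenes or the stereocentre.

Step 10
Reactants: 18 diol
Product: 19 (2E)-2-[(3E)-4-methyl-6-[(1S)-2,6,6-trimethylcyclohex-2-en-1-yl]hex-3-en-1-yl]but-2-ene-1,4-diyl diacetate (target)
Conditions: Ac2O, pyridine, DMAP (cat.), CH2Cl2, 0 °C → rt
Reagents that add atoms: acetic anhydride, CC(=O)OC(C)=O
Why: DMAP-catalysed acetylation of the two primary allylic alcohols should give the diacetate without touching the alkenes.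

**Compound list**

1 | (E)-geranylacetone, (5E)-6,10-dimethylundeca-5,9-dien-2-one | CC(C)=CCC/C(C)=C/CCC(C)=O | starting material
2 | (S)-dihydro-alpha-ionone, 4-[(1S)-2,6,6-trimethylcyclohex-2-en-1-yl]butan-2-one | CC(=O)CC[C@@H]1C(C)=CCCC1(C)C | intermediate
3 | lithium enolate of 2 (terminal, kinetic) | [Li]OC(=C)CC[C@@H]1C(C)=CCCC1(C)C | intermediate
4 | diethyl 4-[(1S)-2,6,6-trimethylcyclohex-2-en-1-yl]but-1-en-2-yl phosphate | C=C(CC[C@@H]1C(C)=CCCC1(C)C)OP(=O)(OCC)OCC | intermediate
5 | lithium acetylide of 6 | [Li]C#CCC[C@@H]1C(C)=CCCC1(C)C | intermediate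
6 | (6S)-6-(but-3-yn-1-yl)-1,5,5-trimethylcyclohex-1-ene | C#CCC[C@@H]1C(C)=CCCC1(C)C | intermediate
7 | oxirane | C1CO1 | starting material
8 | dimethyl[(1E)-2-methyl-4-[(1S)-2,6,6-trimethylcyclohex-2-en-1-yl]but-1-en-1-yl]alane | C[Al](C)/C=C(\C)CC[C@@H]1C(C)=CCCC1(C)C | intermediate
9 | lithium butyl(dimethyl)[(1E)-2-methyl-4-[(1S)-2,6,6-trimethylcyclohex-2-en-1-yl]but-1-en-1-yl]aluminate | [Li+].CCCC[Al-](C)(C)/C=C(\C)CC[C@@H]1C(C)=CCCC1(C)C | intermediate
10 | (3E)-4-methyl-6-[(1S)-2,6,6-trimethylcyclohex-2-en-1-yl]hex-3-en-1-ol | OCC/C=C(\C)CC[C@@H]1C(C)=CCCC1(C)C | intermediate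
11 | (6S)-6-[(3E)-6-iodo-3-methylhex-3-en-1-yl]-1,5,5-trimethylcyclohex-1-ene | ICC/C=C(\C)CC[C@@H]1C(C)=CCCC1(C)C | intermediate
12 | but-2-yne-1,4-diol | OCC#CCO | starting material
13 | cyclic sodium alkenylalanate from trans-hydroalumination of 12 (2,5-dihydro-1,2-oxaaluminol-2-uide, remote oxygen drawn as sodium alkoxide) | [Na+].[Na+].[O-]CC1=CCO[Al-]1(OCCOC)OCCOC | intermediate
14 | (2Z)-2-iodobut-2-ene-1,4-diol | OC/C=C(\I)CO | intermediate
15 | (2Z)-1,4-bis[(tert-butyldimethylsilyl)oxy]-2-iodobut-2-ene | CC(C)(C)[Si](C)(C)OC/C=C(\I)CO[Si](C)(C)C(C)(C)C | intermediate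
16 | [(3E)-4-methyl-6-[(1S)-2,6,6-trimethylcyclohex-2-en-1-yl]hex-3-en-1-yl]zinc iodide | I[Zn]CC/C=C(\C)CC[C@@H]1C(C)=CCCC1(C)C | intermediate
17 | (2E)-1,4-bis[(tert-butyldimethylsilyl)oxy]-2-[(3E)-4-methyl-6-[(1S)-2,6,6-trimethylcyclohex-2-en-1-yl]hex-3-en-1-yl]but-2-ene | CC(C)(C)[Si](C)(C)OC/C=C(\CC/C=C(\C)CC[C@@H]1C(C)=CCCC1(C)C)CO[Si](C)(C)C(C)(C)C | intermediate
18 | (2E)-2-[(3E)-4-methyl-6-[(1S)-2,6,6-trimethylcyclohex-2-en-1-yl]hex-3-en-1-yl]but-2-ene-1,4-diol | OC/C=C(\CC/C=C(\C)CC[C@@H]1C(C)=CCCC1(C)C)CO | intermediate
19 | (2E)-2-[(3E)-4-methyl-6-[(1S)-2,6,6-trimethylcyclohex-2-en-1-yl]hex-3-en-1-yl]but-2-ene-1,4-diyl diacetate | CC(=O)OC/C=C(\CC/C=C(\C)CC[C@@H]1C(C)=CCCC1(C)C)COC(C)=O | target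

**Step count**

Total step count: 10. Longest linear sequence: 8 (steps 1–5 and 8–10); steps 6 and 7 form the side branch to the alkenyl iodide.

**Steps most likely to fail**

1. Step 1 (Proposed new method). The tertiary cation may lose a methyl proton or the C5 proton instead of the ring CH2 proton, may be captured by the carbonyl oxygen, or the short substrate may turn over slowly or with incomplete face selection. The fallback sets out from 1 and uses the established type of cyclase variant that ends the same monocyclisation with methyl deprotonation. This should give the exocyclic isomer (S)-gamma-dihydroionone, 4-[(1S)-2,2-dimethyl-6-methylidenecyclohexyl]butan-2-one F1. The exocyclic alkene of F1 would then be moved into the ring by transition-metal-catalysed alkene isomerisation with PdCl2(MeCN)2 (catalytic, toluene, 40–60 °C), which should stop at the trisubstituted ring alkene. Brønsted or Lewis acids are avoided at this point because they would trigger carbonyl-ene closure of the ketone onto the exocyclic alkene. The fallback returns to the route at 2.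

2. Step 4. Ate-complex formation may be incomplete and the epoxide opening sluggish, so that protonolysis of the alkenylmetal on work-up competes with C–C bond formation. The fallback sets out from 6. The same methylalumination is quenched with I2 to give the alkenyl iodide (6S)-6-[(3E)-4-iodo-3-methylbut-3-en-1-yl]-1,5,5-trimethylcyclohex-1-ene F2. Negishi coupling of F2 with vinylzinc bromide (from vinylmagnesium bromide and ZnBr2; Pd(PPh3)4, a zerovalent palladium catalyst, THF) gives the diene (6S)-1,5,5-trimethyl-6-[(3E)-3-methylhexa-3,5-dien-1-yl]cyclohex-1-ene F3. Hydroboration of the terminal vinyl group of F3 with 9-BBN gives the B-alkyl-9-borabicyclo[3.3.1]nonane F4, and oxidation with NaOH/H2O2 returns to the route at 10.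

3. Step 8. Zinc insertion may be slow, and the alkylzinc reagent may be lost by protodezincation or homocoupling, or by beta-hydride elimination at the alkylpalladium stage. The fallback replaces the cross-coupling by an olefination and sets out from 11. Iodine–lithium exchange (t-BuLi, Et2O, −78 °C) gives the organolithium [(3E)-4-methyl-6-[(1S)-2,6,6-trimethylcyclohex-2-en-1-yl]hex-3-en-1-yl]lithium F5. Addition to commercial (tert-butyldimethylsilyloxy)acetaldehyde gives the secondary alcohol (5E)-1-[(tert-butyldimethylsilyl)oxy]-6-methyl-8-[(1S)-2,6,6-trimethylcyclohex-2-en-1-yl]oct-5-en-2-ol F6 (both carbinol epimers). Dess–Martin oxidation gives the alpha-silyloxy ketone (5E)-1-[(tert-butyldimethylsilyl)oxy]-6-methyl-8-[(1S)-2,6,6-trimethylcyclohex-2-en-1-yl]oct-5-en-2-one F7. Wittig reaction with ethyl (triphenylphosphoranylidene)acetate (toluene, reflux) should give the enoate ethyl (2E,6E)-3-{[(tert-butyldimethylsilyl)oxy]methyl}-7-methyl-9-[(1S)-2,6,6-trimethylcyclohex-2-en-1-yl]nona-2,6-dienoate F8. Alpha-alkoxy ketones are expected to place the ester trans to the CH2OSi group, and any minor geometric isomer would be removed by chromatography. Reduction with iBu2AlH (CH2Cl2, −78 °C) gives the allylic alcohol (2E,6E)-3-{[(tert-butyldimethylsilyl)oxy]methyl}-7-methyl-9-[(1S)-2,6,6-trimethylcyclohex-2-en-1-yl]nona-2,6-dien-1-ol F9, and Bu4NF returns to the route at 18.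

**Further compounds**

F1 | step 1 | (S)-gamma-dihydroionone, 4-[(1S)-2,2-dimethyl-6-methylidenecyclohexyl]butan-2-one | CC(=O)CC[C@@H]1C(=C)CCCC1(C)C
F2 | step 4 | (6S)-6-[(3E)-4-iodo-3-methylbut-3-en-1-yl]-1,5,5-trimethylcyclohex-1-ene | I/C=C(\C)CC[C@@H]1C(C)=CCCC1(C)C
F3 | step 4 | (6S)-1,5,5-trimethyl-6-[(3E)-3-methylhexa-3,5-dien-1-yl]cyclohex-1-ene | C=C/C=C(\C)CC[C@@H]1C(C)=CCCC1(C)C
F4 | step 4 | 9-[(3E)-4-methyl-6-[(1S)-2,6,6-trimethylcyclohex-2-en-1-yl]hex-3-en-1-yl]-9-borabicyclo[3.3.1]nonane | C(C/C=C(\C)CC[C@@H]1C(C)=CCCC1(C)C)B1C2CCCC1CCC2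
F5 | step 8 | [(3E)-4-methyl-6-[(1S)-2,6,6-trimethylcyclohex-2-en-1-yl]hex-3-en-1-yl]lithium | [Li]CC/C=C(\C)CC[C@@H]1C(C)=CCCC1(C)C
F6 | step 8 | (5E)-1-[(tert-butyldimethylsilyl)oxy]-6-methyl-8-[(1S)-2,6,6-trimethylcyclohex-2-en-1-yl]oct-5-en-2-ol (both carbinol epimers) | CC(C)(C)[Si](C)(C)OCC(O)CC/C=C(\C)CC[C@@H]1C(C)=CCCC1(C)C
F7 | step 8 | (5E)-1-[(tert-butyldimethylsilyl)oxy]-6-methyl-8-[(1S)-2,6,6-trimethylcyclohex-2-en-1-yl]oct-5-en-2-one | CC(C)(C)[Si](C)(C)OCC(=O)CC/C=C(\C)CC[C@@H]1C(C)=CCCC1(C)C
F8 | step 8 | ethyl (2E,6E)-3-{[(tert-butyldimethylsilyl)oxy]methyl}-7-methyl-9-[(1S)-2,6,6-trimethylcyclohex-2-en-1-yl]nona-2,6-dienoate | CCOC(=O)/C=C(\CC/C=C(\C)CC[C@@H]1C(C)=CCCC1(C)C)CO[Si](C)(C)C(C)(C)C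
F9 | step 8 | (2E,6E)-3-{[(tert-butyldimethylsilyl)oxy]methyl}-7-methyl-9-[(1S)-2,6,6-trimethylcyclohex-2-en-1-yl]nona-2,6-dien-1-ol | OC/C=C(\CC/C=C(\C)CC[C@@H]1C(C)=CCCC1(C)C)CO[Si](C)(C)C(C)(C)C
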